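**Strategy.** Ring B (C5–C10) is not closed by cyclisation but grown from a cyclopentane. Its C8(=CH2)–C9(H)(side chain)–C10(quaternary) array is a masked 2-alkylcyclohexanone, which an oxidative 1,2-shift delivers from a (Z)-alkylidene trans-hydrindane: trivalent iodine activates C9, C10 migrates from C8 to C9, and ring B, the C9–C10 bond and the C8 carbonyl arise together, C9 being set by equilibration. The hydrindanone carrying C4, C5 and C10 comes from (+)-podocarpic acid by exhaustive cleavage of its phenol ring and ketonisation of the resulting adipic acid. Methylenation and alkyne carboalumination complete the labdane.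

Key step: step 6

Assumption: natural (+)-podocarpic acid, whose C4, C5 and C10 configuration is that of the target, is taken as a purchasable starting material; labdane numbering is used from compound 6 onward (ketone carbon = C8, ylide carbon = C9).

**Step 1**
Reactants: 1 (+)-podocarpic acid
Product: 2 methyl podocarpate
Conditions: MeI, KHCO3, DMF, 23 °C
Reagents that add atoms: iodomethane, CI
Why: SN2 O-alkylation of the carboxylate is insensitive to the axial neopentyl hindrance at C19 and hydrogencarbonate leaves the phenol un-ionised; the ester masks C19 so that only the two new carboxyl groups can react in step 3.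

**Step 2**
Reactants: 2 methyl podocarpate
Product: 3 seco diacid (3-[2-carboxy-6-(methoxycarbonyl)-2,6-dimethylcyclohexyl]propanoic acid, C4/C5/C10 configuration of 2 retained)
Conditions: RuCl3·xH2O (5 mol %), NaIO4 (excess), MeCN/EtOAc/H2O, 23 °C
Reagents that add atoms: sodium periodate, [Na+].[O-]I(=O)(=O)=O; water, O
Why: RuO4 generated in situ should degrade the electron-rich phenol ring oxidatively and leave a carboxyl group at each of the two ring-fusion carbons (the known fate of ring-A-aromatic steroids under these conditions), while the sp3 stereocentres C4, C5 and C10 and the hindered ester are untouched.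

**Step 3**
Reactants: 3 seco diacid
Product: 6 methyl 4,7a-dimethyl-1-oxooctahydro-1H-indene-4-carboxylate (trans-fused hydrindanone), via cyclic anhydride 4 (not isolated), via β-keto acid 5 (not isolated)
Conditions: Ac2O, NaOAc (cat.), 140 °C; then volatiles off, 250 °C
Reagents that add atoms: none
Why: Blanc cyclisation (ketonic decarboxylation of a 1,6-diacid through its anhydride): the only enolisable carbon, the CH2 next to the side-chain carboxyl, acylates the activated ring carboxyl in a five-membered mode and the β-keto acid 5 loses CO2, the unactivated C19 methyl ester cannot compete, and the trans ring fusion is fixed because C5 is not α to the new carbonyl.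

**Step 4**
Reactants: 7 5-chloropent-1-yne; 8 triphenylphosphine
Product: 10 (pent-4-yn-1-yl)triphenylphosphonium iodide, via 5-iodopent-1-yne 9 (not isolated)
Conditions: NaI, MeCN, reflux
Reagents that add atoms: sodium iodide, [Na+].[I-]
Why: Finkelstein exchange gives the primary iodide in situ, which quaternises triphenylphosphine by SN2 while the alkyne is inert.

**Step 5**
Reactants: 6 hydrindanone; 10 phosphonium iodide
Product: 12 methyl (1Z)-4,7a-dimethyl-1-(pent-4-yn-1-ylidene)octahydro-1H-indene-4-carboxylate, via phosphonium ylide 11 (not isolated)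
Conditions: NaN(SiMe3)2 (1 equiv per 10), THF, 0 °C; then 6, reflux
Reagents that add atoms: none
Why: Wittig olefination of a neopentyl cyclopentanone of the 17-oxo-steroid type, which is known to accept non-stabilised ylides at reflux; one equivalent of base gives the ylide because the phosphonium α-CH2 is far more acidic than the alkyne C–H, and the alkene geometry (Z expected) has no consequence because C9 is equilibrated in step 6.

**Step 6**
Reactants: 12 (Z)-alkylidene hydrindane
Product: 15 methyl 8-oxo-15,16,17-trinorlabd-13-yn-19-oate (9α-H), via methoxy iodane adduct 13 (not isolated), via 9-epi ketone 14 (not isolated)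
Conditions: PhI(OH)OTs (1.1 equiv), MeOH/H2O 95:5, 0 → 23 °C; then NaOMe, 23 °C
Reagents that add atoms: water, O
Why: PhI(OH)OTs adds to the electron-rich trisubstituted C8=C9 bond from the α face (anti to the β C20 methyl) in the Markovnikov sense, iodine on C9 and methanol on the tertiary C8, to give 13; iodobenzene then leaves from C9 while the C8–C10 bond migrates to C9 with inversion, pushed by the C8 methoxy oxygen, and the oxocarbenium ion so formed is hydrolysed by the water present to the C8 ketone. The closest known reaction types are the oxidative ring expansion of alkylidenecycloalkanes by PhI(OH)OTs or Tl(NO3)3 (the Wittig–ring-expansion sequence) and the D-homoannulation of 17-hydroxy-20-sulfonyloxy steroids, which is the same 1,2-shift in a trans-hydrindane. No ring is closed by cyclisation: ring B (C5–C6–C7–C8–C9–C10) arises by enlargement of the cyclopentane C5–C6–C7–C8–C10, C9 being inserted between C8 and C10 as the C9–C10 bond forms. C10 migrates with retention, and C9, delivered stereospecifically from the Z-alkene as the axial 9α-chain epimer 14, lies α to the new carbonyl and is equilibrated by NaOMe to the equatorial 9β-chain, 9α-H isomer 15 of the trans-decalin chair. The step needs migration of C10 and not C7 and attack on the alkene and not the alkyne: the quaternary C10 has the higher migratory aptitude and the rotamer that sets C8–C10 anti to the C9–I bond keeps the iodanyl group over C7H2 and the chain on the open α face, whereas the rotamer needed for C7 migration pushes the chain against the C20 methyl; the terminal alkyne is much less nucleophilic toward trivalent iodine at 0 °C.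

**Step 7**
Reactants: 15 ring-expanded ketone
Product: 16 methyl 15,16-dinorlabd-8(17)-en-13-yn-19-oate
Conditions: Ph3PCH3Br, KN(SiMe3)2, THF, 0 → 60 °C
Reagents that add atoms: methyltriphenylphosphonium bromide, C[P+](c1ccccc1)(c1ccccc1)c1ccccc1.[Br-]
Why: Wittig methylenation of a hindered 2-alkylcyclohexanone, standard for 8-oxo-17-norlabdanes; the ylide does not deprotonate the alkyne appreciably and any enolisation returns the thermodynamic 9α-H configuration.

**Step 8**
Reactants: 16 enyne ester
Product: 19 methyl isocupressate (methyl (13E)-15-hydroxylabda-8(17),13-dien-19-oate), via alkenylalane 17 (not isolated), via lithium alkenylaluminate 18 (not isolated)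
Conditions: Me3Al, Cp2ZrCl2 (0.25 equiv), CH2Cl2, 0 → 23 °C; volatiles off; n-BuLi, THF, −78 °C; (CH2O)n, −78 → 23 °C; aq. NH4Cl
Reagents that add atoms: trimethylaluminium, C[Al](C)C; paraformaldehyde (as formaldehyde), C=O
Why: Negishi carboalumination: zirconocene-catalysed syn addition of CH3–Al across the terminal alkyne places the methyl on C13 and aluminium on C14, and hydroxymethylation of the derived aluminate by formaldehyde proceeds with retention, so the 13E geometry follows from the syn addition; the hindered ester and the 1,1-disubstituted C8(17) alkene should not react.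

**Step 9**
Reactants: 19 methyl isocupressate
Product: 20 isocupressic acid
Conditions: NaSEt, DMF, 100 °C; then 1 M HCl
Reagents that add atoms: none
Why: Thiolate SN2 dealkylation attacks the ester methyl carbon and so bypasses the axial, neopentyl acyl carbon that resists saponification; the alkenes and the free allylic alcohol are inert to thiolate.

**Step 10**
Reactants: 20 isocupressic acid
Product: 21 15-acetoxyisocupressic acid
Conditions: Ac2O, pyridine, DMAP (cat.), CH2Cl2, 0 → 23 °C; aqueous work-up
Reagents that add atoms: acetic anhydride, CC(=O)OC(C)=O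
Why: The primary allylic alcohol is acylated much faster than the hindered tertiary carboxyl, and any mixed anhydride formed there is hydrolysed on aqueous work-up.

**Compound list**

1 | (+)-podocarpic acid (12-hydroxypodocarpa-8,11,13-trien-19-oic acid; 4β-CO2H, 4α-CH3, 5α-H, 10β-CH3) | Oc1ccc2c(c1)[C@@]1(C)CCC[C@](C)(C(=O)O)[C@@H]1CC2 | starting material
2 | methyl podocarpate (methyl 12-hydroxypodocarpa-8,11,13-trien-19-oate) | Oc1ccc2c(c1)[C@@]1(C)CCC[C@](C)(C(=O)OC)[C@@H]1CC2 | intermediate
3 | seco diacid, 3-[2-carboxy-6-(methoxycarbonyl)-2,6-dimethylcyclohexyl]propanoic acid (CO2CH3 β on C4, side chain β and H α on C5, CH3 β and CO2H α on C10) | OC(=O)[C@@]1(C)CCC[C@](C)(C(=O)OC)[C@@H]1CCC(=O)O | intermediate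
4 | seven-membered cyclic anhydride of 3 | O=C1OC(=O)[C@@]2(C)CCC[C@](C)(C(=O)OC)[C@@H]2CC1 | intermediate (not isolated)
5 | β-keto acid, 4-(methoxycarbonyl)-4,7a-dimethyl-1-oxooctahydro-1H-indene-2-carboxylic acid (C2 epimers) | O=C1C(C(=O)O)C[C@@H]2[C@]1(C)CCC[C@]2(C)C(=O)OC | intermediate (not isolated)
6 | methyl 4,7a-dimethyl-1-oxooctahydro-1H-indene-4-carboxylate, trans-fused (3a-H α, 7a-CH3 β, 4-CO2CH3 β, 4-CH3 α) | O=C1CC[C@@H]2[C@]1(C)CCC[C@]2(C)C(=O)OC | intermediate
7 | 5-chloropent-1-yne | C#CCCCCl | starting material
8 | triphenylphosphine | c1ccc(cc1)P(c1ccccc1)c1ccccc1 | starting material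
9 | 5-iodopent-1-yne | C#CCCCI | intermediate (not isolated)
10 | (pent-4-yn-1-yl)triphenylphosphonium iodide | C#CCCC[P+](c1ccccc1)(c1ccccc1)c1ccccc1.[I-] | intermediate
11 | (pent-4-yn-1-ylidene)triphenylphosphorane | C#CCCC=P(c1ccccc1)(c1ccccc1)c1ccccc1 | intermediate (not isolated)
12 | methyl (1Z)-4,7a-dimethyl-1-(pent-4-yn-1-ylidene)octahydro-1H-indene-4-carboxylate (chain cis to C10; ring stereocentres as in 6) | C#CCC/C=C1/CC[C@@H]2[C@]1(C)CCC[C@]2(C)C(=O)OC | intermediate
13 | methoxy iodane adduct: C8–OCH3, C9–I(Ph)(OTs) (C8/C9 configuration not assigned) | COC1(C(CCC#C)I(OS(=O)(=O)c3ccc(C)cc3)c3ccccc3)CC[C@@H]2[C@]1(C)CCC[C@]2(C)C(=O)OC | intermediate (not isolated)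
14 | methyl 8-oxo-15,16,17-trinor-9-epi-labd-13-yn-19-oate (9β-H, chain α) | O=C1CC[C@@H]2[C@](C)(CCC[C@]2(C)C(=O)OC)[C@@H]1CCC#C | intermediate (not isolated)
15 | methyl 8-oxo-15,16,17-trinorlabd-13-yn-19-oate (4β-CO2CH3, 5α-H, 9α-H, 10β-CH3) | O=C1CC[C@@H]2[C@](C)(CCC[C@]2(C)C(=O)OC)[C@H]1CCC#C | intermediate
16 | methyl 15,16-dinorlabd-8(17)-en-13-yn-19-oate | C=C1CC[C@@H]2[C@](C)(CCC[C@]2(C)C(=O)OC)[C@H]1CCC#C | intermediate
17 | (13E)-C14-dimethylalanyl alkene (Al trans to C12) | C=C1CC[C@@H]2[C@](C)(CCC[C@]2(C)C(=O)OC)[C@H]1CC/C(C)=C/[Al](C)C | intermediate (not isolated)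
18 | lithium butyl(dimethyl)alkenylaluminate derived from 17 | C=C1CC[C@@H]2[C@](C)(CCC[C@]2(C)C(=O)OC)[C@H]1CC/C(C)=C/[Al-](C)(C)CCCC.[Li+] | intermediate (not isolated)
19 | methyl isocupressate, methyl (13E)-15-hydroxylabda-8(17),13-dien-19-oate | C=C1CC[C@@H]2[C@](C)(CCC[C@]2(C)C(=O)OC)[C@H]1CC/C(C)=C/CO | intermediate
20 | isocupressic acid, (13E)-15-hydroxylabda-8(17),13-dien-19-oic acid | C=C1CC[C@@H]2[C@](C)(CCC[C@]2(C)C(=O)O)[C@H]1CC/C(C)=C/CO | intermediate
21 | 15-acetoxyisocupressic acid, (13E)-15-acetoxylabda-8(17),13-dien-19-oic acid | C=C1CC[C@@H]2[C@](C)(CCC[C@]2(C)C(=O)O)[C@H]1CC/C(C)=C/COC(C)=O | target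

**Step count and risks**

Total step count: 10. Longest linear sequence: 9 steps (steps 1–3 and 5–10); step 4 is a one-step side branch.

Steps most likely to fail:

Step 6. The 1,2-shift may be diverted: C7 may migrate instead of C10, methanol may capture the iodane without rearrangement, or the iodine reagent may attack the alkyne. The fallback sets out from 12 and comes back at 15, and carries out the same bond shift on a preformed leaving group. OsO4 (cat.) with N-methylmorpholine N-oxide should dihydroxylate the C8=C9 bond from the α face, the alkyne being inert, to give the 8α,9-diol F1. MsCl/pyridine should sulfonylate only the secondary C9 hydroxyl to give the hydroxy mesylate F2. Et3Al in CH2Cl2 at −78 °C should then induce the semipinacol shift of C10 to 14, which NaOMe/MeOH equilibrates to 15.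

Step 3. Thermal ketonisation may stall at oligomeric anhydrides or end in charring. The fallback sets out from 3 and comes back at 6, and closes the ring under base with differentiated acyl groups. MeOH with catalytic H2SO4 at 23 °C should esterify only the unhindered side-chain carboxyl to give the acid diester F3. Carbonyldiimidazole turns the remaining ring carboxyl into the acyl imidazolide F4. LiN(SiMe3)2 (2 equiv, THF, −78 °C) forms the side-chain ester enolate, which is C-acylated by the imidazolide (far more electrophilic than the axial C19 ester) to give the β-keto ester F5. Krapcho dealkoxycarbonylation (LiCl, wet DMSO, 150 °C) gives 6.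

Step 5. Enolisation of the neopentyl ketone by the ylide, or slow addition, may leave 6 unchanged. The fallback sets out from 6 and comes back at 15, and assembles the alkylidene by addition and allylic transposition. Vinylmagnesium bromide with CeCl3 should add from the α face to give the tertiary allylic alcohol F6. PBr3 converts it with allylic transposition into the primary (E)-allylic bromide F7. Lithiated 1-(trimethylsilyl)propyne (CuI cat.) displaces bromide at the primary carbon to give the silylated enyne F8. K2CO3/MeOH removes the silyl group to give the (E)-alkylidene F9, the geometric isomer of 12, which is taken through the conditions of step 6 to rejoin the route at 15.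

**Further compounds**

F1 | step 6 | 8α,9-diol from 12 (methyl 1-hydroxy-1-(1-hydroxypent-4-yn-1-yl)-4,7a-dimethyloctahydro-1H-indene-4-carboxylate) | C#CCC[C@H](O)[C@@]1(O)CC[C@@H]2[C@]1(C)CCC[C@]2(C)C(=O)OC
F2 | step 6 | C9 mesylate of F1 (tertiary C8 hydroxyl free) | C#CCC[C@H](OS(C)(=O)=O)[C@@]1(O)CC[C@@H]2[C@]1(C)CCC[C@]2(C)C(=O)OC
F3 | step 3 | acid diester, methyl 3-[2-carboxy-6-(methoxycarbonyl)-2,6-dimethylcyclohexyl]propanoate | OC(=O)[C@@]1(C)CCC[C@](C)(C(=O)OC)[C@@H]1CCC(=O)OC
F4 | step 3 | acyl imidazolide of F3 | O=C(n1ccnc1)[C@@]1(C)CCC[C@](C)(C(=O)OC)[C@@H]1CCC(=O)OC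
F5 | step 3 | β-keto ester, dimethyl 4,7a-dimethyl-1-oxooctahydro-1H-indene-2,4-dicarboxylate (C2 epimers) | O=C1C(C(=O)OC)C[C@@H]2[C@]1(C)CCC[C@]2(C)C(=O)OC
F6 | step 5 | tertiary allylic alcohol, methyl 1α-ethenyl-1β-hydroxy-4,7a-dimethyloctahydro-1H-indene-4-carboxylate | C=C[C@]1(O)CC[C@@H]2[C@]1(C)CCC[C@]2(C)C(=O)OC
F7 | step 5 | (E)-allylic bromide, methyl (1E)-1-(2-bromoethylidene)-4,7a-dimethyloctahydro-1H-indene-4-carboxylate | BrC/C=C1\CC[C@@H]2[C@]1(C)CCC[C@]2(C)C(=O)OC
F8 | step 5 | silylated enyne, methyl (1E)-4,7a-dimethyl-1-[5-(trimethylsilyl)pent-4-yn-1-ylidene]octahydro-1H-indene-4-carboxylate | C[Si](C)(C)C#CCC/C=C1\CC[C@@H]2[C@]1(C)CCC[C@]2(C)C(=O)OC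
F9 | step 5 | (E)-isomer of 12 | C#CCC/C=C1\CC[C@@H]2[C@]1(C)CCC[C@]2(C)C(=O)OC
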